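Cuts, in retrosynthetic order: C1–O2 with C8–H (lactone bridge), C5–C8 (oxolane ring), C1–O7 and C1=C8 (acetal, Wittig). In the hydrocarbon the cuts are C4′–C4a′ (ring A), C2′–CH3 and C1′–C2′.
Enabling feature: in ring A (C1′, C2′, C3′, C4′, C4a′, C8a′) the ring-fusion carbon C4a′ bears H and is allylic to the C8′=C8a′ alkene of ring B. C4′–C4a′–C8a′=C8′ is therefore the homoallylic array that a carbonyl-ene reaction of a C4′ aldehyde with a C4a′=C8a′ cyclohexene leaves once the C4′ oxygen is removed.
Forward: ring B is bought as 2,2-dimethylcyclohexanone, and an Ireland–Claisen shift plus a methylation attach the C1′–C4′/C8 chain. Ring A closes by the ene reaction, the oxolane ring (O7, C1, C8, C5, C6) by radical closure, and the δ-lactone ring (C1, O2, C3, C4, C5, C8) last.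
Stereochemistry: an oxazaborolidine-catalysed reduction sets one carbinol centre, relayed to C1′ ([3,3] shift), C2′ (allylic-strain-controlled methylation) and C4a′ (chair-like ene closure). C6 is bought with (R)-but-3-ene-1,2-diol and relayed to C5 (radical closure) and to C8 and C1 (final anti addition across C1=C8).

Key step: step 11

Remark: primed locants are those of the octahydronaphthalene and unprimed ones those of the 2,7-dioxabicyclo[3.2.1]octan-3-one (C1 acetal, O2, C3 C=O, C4, C5, C6 CHCO2Me, O7, C8), and they label the same atoms in every precursor. The CIP letter at C1′ switches between R and S because the ranking of C2′ against C8a′ depends on what C8 carries; the spatial arrangement never changes. Compounds 1, 2, 7, 24 and 25 are taken as purchasable.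

Step 1
Reactants: 1 2,2-dimethylcyclohexan-1-one; 2 acetaldehyde
Product: 3 6-(1-hydroxyethyl)-2,2-dimethylcyclohexan-1-one (racemic; both diastereomers)
Conditions: LiN(iPr)2, THF, −78 °C; then 2; aq. NH4Cl
Reagents that add atoms: none
Why: Directed aldol addition of the only possible lithium enolate of 1 to acetaldehyde; both new stereocentres disappear in step 2, so their configuration does not matter.

Step 2
Reactants: 3 6-(1-hydroxyethyl)-2,2-dimethylcyclohexan-1-one
Product: 5 (E)-6-ethylidene-2,2-dimethylcyclohexan-1-one, via mesylate 4 (not isolated)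
Conditions: MsCl, Et3N, CH2Cl2, 0 °C; then DBU, rt
Reagents that add atoms: methanesulfonyl chloride CS(=O)(=O)Cl (retained only in 4)
Why: Mesylation and E1cB elimination complete the aldol condensation, and the E isomer is expected because the methyl group turns away from the carbonyl oxygen under the equilibrating DBU conditions.

Step 3
Reactants: 5 (E)-6-ethylidene-2,2-dimethylcyclohexan-1-one
Product: 6 (1S,2E)-2-ethylidene-6,6-dimethylcyclohexan-1-ol
Conditions: (S)-2-methyl-CBS-oxazaborolidine (cat.), BH3·SMe2, THF, −20 °C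
Reagents that add atoms: none
Why: Corey–Bakshi–Shibata 1,2-reduction of an enone; with the quaternary flank as the large group and the flat alkylidene flank as the small one, the S catalyst should deliver hydride to the face that gives the S carbinol, the only source of absolute configuration for the hydrocarbon half.

Step 4
Reactants: 7 methyl 4,4-dimethoxybutanoate
Product: 8 4,4-dimethoxybutanoic acid
Conditions: LiOH, THF–H2O, rt; then cold dilute HCl to pH 4
Reagents that add atoms: lithium hydroxide [Li+].[OH-]
Why: Ester saponification; the acetal is inert to base and survives the brief, mild acidification.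

Step 5
Reactants: 6 (1S,2E)-2-ethylidene-6,6-dimethylcyclohexan-1-ol; 8 4,4-dimethoxybutanoic acid
Product: 9 (1S,2E)-2-ethylidene-6,6-dimethylcyclohexyl 4,4-dimethoxybutanoate
Conditions: EDC·HCl, DMAP, CH2Cl2, rt
Reagents that add atoms: none
Why: Steglich-type carbodiimide esterification with DMAP as acyl-transfer catalyst acylates the hindered allylic alcohol without ionising it, so the carbinol centre is untouched.

Step 6
Reactants: 9 (1S,2E)-2-ethylidene-6,6-dimethylcyclohexyl 4,4-dimethoxybutanoate
Product: 12 (3S)-2-(2,2-dimethoxyethyl)-3-(3,3-dimethylcyclohex-1-en-1-yl)butanoic acid (C2′ epimers), via silyl ketene acetal 10 (not isolated), via trimethylsilyl ester 11 (not isolated)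
Conditions: LiN(iPr)2, THF, −78 °C; Me3SiCl; then 60 °C; K2CO3, MeOH–H2O; pH 4
Reagents that add atoms: chlorotrimethylsilane C[Si](C)(C)Cl (retained only in 10 and 11)
Why: Ireland–Claisen rearrangement: the [3,3] shift is suprafacial on the allyl unit, so C1′–C2′ forms on the face from which the pseudoaxial C–O bond leaves and the S carbinol centre becomes the C1′ centre while the alkene moves into ring B as C4a′=C8a′, which holds for chair or boat and for either ketene acetal geometry, and the C2′ epimers converge in step 7.

Step 7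
Reactants: 12 (3S)-2-(2,2-dimethoxyethyl)-3-(3,3-dimethylcyclohex-1-en-1-yl)butanoic acid
Product: 14 (2R,3R)-2-(2,2-dimethoxyethyl)-3-(3,3-dimethylcyclohex-1-en-1-yl)-2-methylbutanoic acid, via dilithium enediolate 13 (not isolated)
Conditions: LiN(iPr)2 (2.3 equiv), THF–DMPU, 0 °C; MeI, −78 to 0 °C; pH 4
Reagents that add atoms: iodomethane CI; lithium diisopropylamide CC(C)[N-]C(C)C.[Li+] (lithium of 13 only)
Why: α-Alkylation of a carboxylic acid dianion: allylic 1,3-strain holds C1′–H in the enediolate plane next to an OLi group, the cyclohexenyl group shields one face, and methyl iodide should enter from the face of the small C1′ methyl group, which sets quaternary C2′ with the two methyl groups in the relationship that becomes cis on ring A.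

Step 8
Reactants: 14 (2R,3R)-2-(2,2-dimethoxyethyl)-3-(3,3-dimethylcyclohex-1-en-1-yl)-2-methylbutanoic acid
Product: 15 (2R,3R)-2-(2,2-dimethoxyethyl)-3-(3,3-dimethylcyclohex-1-en-1-yl)-2-methylbutan-1-ol
Conditions: LiAlH4, THF, reflux
Reagents that add atoms: none
Why: Hydride reduction of the hindered acid to the neopentyl alcohol (C8 at the alcohol level); acetal, alkene and stereocentres are unaffected.

Step 9
Reactants: 15 (2R,3R)-2-(2,2-dimethoxyethyl)-3-(3,3-dimethylcyclohex-1-en-1-yl)-2-methylbutan-1-ol
Product: 16 tert-butyldiphenylsilyl ether of 15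
Conditions: t-BuPh2SiCl, imidazole, DMF, rt
Reagents that add atoms: tert-butyl(chloro)diphenylsilane CC(C)(C)[Si](Cl)(c1ccccc1)c1ccccc1
Why: Silyl ether formation; the bulky, weakly basic silyl ether is chosen so that the C8 oxygen cannot chelate aluminium in step 11 and so that this arm seeks the equatorial site.

Step 10
Reactants: 16 tert-butyldiphenylsilyl ether of 15
Product: 17 (3R,4R)-3-{[tert-butyl(diphenyl)silyl]oxymethyl}-4-(3,3-dimethylcyclohex-1-en-1-yl)-3-methylpentanal
Conditions: PPTS, acetone–H2O, 50 °C
Reagents that add atoms: water O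
Why: Mild acid-catalysed acetal hydrolysis frees the C4′ aldehyde under conditions too weak to start a Prins reaction or to cleave the silyl ether.

Step 11
Reactants: 17 (3R,4R)-3-{[tert-butyl(diphenyl)silyl]oxymethyl}-4-(3,3-dimethylcyclohex-1-en-1-yl)-3-methylpentanal
Product: 18 (1R,3R,4R,8aS)-3-{[tert-butyl(diphenyl)silyl]oxymethyl}-3,4,8,8-tetramethyl-1,2,3,4,6,7,8,8a-octahydronaphthalen-1-ol (C4′ alcohol; OH axial; cis to the C2′ methyl group)
Conditions: Me2AlCl (1.5 equiv), CH2Cl2, −78 to −20 °C
Reagents that add atoms: none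
Why: Me2AlCl binds the C4′ aldehyde, the less substituted alkene carbon C4a′ attacks C4′ while positive charge builds on tertiary C8a′, and the C8′ hydrogen on the same face passes to oxygen through a six-membered array, after which loss of methane gives the aluminium alkoxide and makes the step irreversible. This is the Lewis-acid-promoted intramolecular carbonyl-ene reaction of the class in which the tether sits on the central ene carbon, a standard Me2AlCl route to 3-alkylidenecyclohexanols. Ring A closes as a six-membered chair, endo with respect to the alkene (C4a′ and C8a′ both end in the ring) and exo with respect to the carbonyl group. C4a′ is set by the choice between two chairs: the wanted one keeps C1′–CH3 and the CH2OSi arm equatorial with only C2′–CH3 axial and leaves C4a′–H axial and trans to both methyl groups, whereas its rival must put C1′–CH3 and the CH2OSi arm axial, the latter syn-diaxial to the aluminium-bound oxygen; C4′ carries its oxygen axial because only there can it reach the C8′ hydrogen, and this centre is deleted in step 13. The position of the new alkene (C8′=C8a′, not C1′=C8a′) follows from the concerted hydrogen transfer, since C1′–H lies in the tether and points away from oxygen. Chemoselectivity is secured because the non-chelating silyl ether is the only other function and Me2AlCl scavenges stray protons.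

Step 12
Reactants: 18 C4′ alcohol
Product: 19 O-(C4′) S-methyl dithiocarbonate (xanthate) of 18
Conditions: NaH, CS2, THF, 0 °C to rt; then MeI
Reagents that add atoms: carbon disulfide S=C=S; iodomethane CI
Why: Xanthate formation, the first half of the Barton–McCombie deoxygenation; the small electrophile CS2 reaches even the hindered axial alkoxide.

Step 13
Reactants: 19 xanthate of 18
Product: 20 tert-butyl(diphenyl){[(1R,2R,4aS)-1,2,5,5-tetramethyl-1,2,3,4,4a,5,6,7-octahydronaphthalen-2-yl]methoxy}silane
Conditions: Bu3SnH (concentrated), AIBN, toluene, 100 °C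
Reagents that add atoms: none
Why: Barton–McCombie deoxygenation; the secondary C4′ radical is homoallylic, so a high stannane concentration is used to trap it before 3-exo closure onto C8a′, and the neighbouring C4a′ centre is not touched.

Step 14
Reactants: 20 silyl ether
Product: 21 [(1R,2R,4aS)-1,2,5,5-tetramethyl-1,2,3,4,4a,5,6,7-octahydronaphthalen-2-yl]methanol
Conditions: Bu4NF, THF, 50 °C; aq. NH4Cl
Reagents that add atoms: none
Why: Fluoride cleavage of the silyl ether, driven by the strong Si–F bond, with no effect on alkene or stereocentres.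

Step 15
Reactants: 21 neopentyl alcohol
Product: 22 (1R,2R,4aS)-1,2,5,5-tetramethyl-1,2,3,4,4a,5,6,7-octahydronaphthalene-2-carbaldehyde
Conditions: Dess–Martin periodinane, NaHCO3, CH2Cl2, 0 °C
Reagents that add atoms: none
Why: Dess–Martin oxidation under buffered conditions leaves the alkene alone, and the aldehyde (C8) has no α-hydrogen to lose.

Step 16
Reactants: 22 C8 aldehyde
Product: 23 (1S,2R,4aS)-2-(2-methoxyethenyl)-1,2,5,5-tetramethyl-1,2,3,4,4a,5,6,7-octahydronaphthalene (E/Z mixture)
Conditions: MeOCH2PPh3Cl, KN(SiMe3)2, THF, 0 °C to rt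
Reagents that add atoms: (methoxymethyl)triphenylphosphonium chloride COC[P+](c1ccccc1)(c1ccccc1)c1ccccc1.[Cl-]
Why: Wittig methoxymethylenation, reliable for α-quaternary aldehydes, adds C1 at the aldehyde oxidation level; the E/Z mixture is used as such because both alkene carbons are reset later.

Step 17
Reactants: 24 (R)-but-3-ene-1,2-diol; 25 tert-butyl acrylate
Product: 26 tert-butyl (2E,4R)-4,5-dihydroxypent-2-enoate
Conditions: second-generation Hoveyda–Grubbs catalyst RuCl2(H2IMes)(=CH-C6H4-2-OiPr) (cat.), CH2Cl2, 40 °C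
Reagents that add atoms: none
Why: Olefin cross-metathesis of a terminal allylic alcohol with an acrylate gives the E γ-hydroxy enoate (C3–C6); the C6 carbinol centre comes from the purchased diol and takes no part.

Step 18
Reactants: 26 tert-butyl (2E,4R)-4,5-dihydroxypent-2-enoate
Product: 27 (2R,3E)-5-tert-butoxy-2-hydroxy-5-oxopent-3-enoic acid
Conditions: TEMPO (cat.), PhI(OAc)2, MeCN–H2O, rt
Reagents that add atoms: water O
Why: Nitroxyl-catalysed oxidation selects the primary alcohol of the 1,2-diol and carries it through the aldehyde hydrate to the acid, while the secondary alcohol, deactivated by the enoate, should stay.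

Step 19
Reactants: 27 hydroxy acid
Product: 28 5-tert-butyl 1-methyl (2R,3E)-2-hydroxypent-3-enedioate
Conditions: Me3SiCHN2, toluene–MeOH, 0 °C
Reagents that add atoms: (trimethylsilyl)diazomethane C[Si](C)(C)C=[N+]=[N-]
Why: Methyl ester formation with a diazoalkane is neutral and so avoids base, which would isomerise the γ-hydroxy enoate or racemise C6.

Step 20
Reactants: 23 enol ether; 28 5-tert-butyl 1-methyl (2R,3E)-2-hydroxypent-3-enedioate
Product: 29 mixed iodoacetal: C8 bears I and the decalin; C1 bears OMe and O7–C6 (mixture at C1 and C8)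
Conditions: N-iodosuccinimide, 4 Å molecular sieves, CH2Cl2, −40 to 0 °C
Reagents that add atoms: N-iodosuccinimide O=C1CCC(=O)N1I
Why: Iodoalkoxylation of an enol ether (haloacetalisation, first half of the Ueno–Stork sequence): the electron-rich C1=C8 bond reacts far faster than the ring alkene, iodine ends on C8 and alcohol 28 adds to the oxocarbenium carbon C1, and the uncontrolled C1 and C8 centres are erased in steps 21 to 23.

Step 21
Reactants: 29 mixed iodoacetal
Product: 30 methyl (2R,3R)-3-(2-tert-butoxy-2-oxoethyl)-5-methoxy-4-[(1S,2R,4aS)-1,2,5,5-tetramethyl-1,2,3,4,4a,5,6,7-octahydronaphthalen-2-yl]oxolane-2-carboxylate (mixture at C1 and C8)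
Conditions: Bu3SnH, Et3B, air, toluene, −40 °C
Reagents that add atoms: none
Why: Ueno–Stork 5-exo-trig radical cyclisation: the nucleophilic C8 radical adds to C5, the β-carbon of the enoate, through a chair-like transition state with the C6 ester pseudoequatorial, which should place the new C5 side chain trans to CO2Me, and the early transition state with its long forming bond tolerates the neopentyl radical centre.

Step 22
Reactants: 30 2-methoxyoxolane
Product: 31 methyl (2R,3R)-3-(2-tert-butoxy-2-oxoethyl)-4-[(1R,2R,4aS)-1,2,5,5-tetramethyl-1,2,3,4,4a,5,6,7-octahydronaphthalen-2-yl]-2,3-dihydrofuran-2-carboxylate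
Conditions: Me3SiOTf, iPr2NEt, CH2Cl2, −20 °C to rt
Reagents that add atoms: none
Why: Conversion of an acetal into its enol ether with a silyl triflate and a hindered amine: the more basic exocyclic methoxy group is silylated and leaves, and the only β-hydrogen, C8–H, is removed, which erases the uncontrolled C1 and C8 centres and leaves C5 and C6 alone.

Step 23
Reactants: 31 2,3-dihydrofuran
Product: 33 methyl (1S,5R,6R,8R)-3-oxo-8-[(1S,2R,4aS)-1,2,5,5-tetramethyl-1,2,3,4,4a,5,6,7-octahydronaphthalen-2-yl]-2,7-dioxabicyclo[3.2.1]octane-6-carboxylate (target), via oxocarbenium ion 32 (not isolated)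
Conditions: CF3CO2H, CH2Cl2, −20 to 0 °C
Reagents that add atoms: none
Why: Acid-catalysed addition of a carboxyl oxygen to a cyclic enol ether (the reaction that makes tetrahydropyranyl esters), here intramolecular with the tert-butyl ester as nucleophile and loss of isobutene: the ester arm on C5 reaches C1 only from its own face, which fixes C1, and external protonation of C8 on the opposite, less hindered face (anti addition) puts the decalin over the lactone bridge, the arrangement that also avoids the exo ester on C6 and should therefore prevail if the addition is reversible.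

Compound list
1 | 2,2-dimethylcyclohexan-1-one | CC1(C)CCCCC1=O | starting material
2 | acetaldehyde | CC=O | starting material
3 | 6-(1-hydroxyethyl)-2,2-dimethylcyclohexan-1-one | CC(O)C1CCCC(C)(C)C1=O | intermediate
4 | 1-(3,3-dimethyl-2-oxocyclohexyl)ethyl methanesulfonate (not isolated) | CC(OS(C)(=O)=O)C1CCCC(C)(C)C1=O | intermediate
5 | (E)-6-ethylidene-2,2-dimethylcyclohexan-1-one | C/C=C1/C(=O)C(C)(C)CCC1 | intermediate
6 | (1S,2E)-2-ethylidene-6,6-dimethylcyclohexan-1-ol | C/C=C1/[C@@H](O)C(C)(C)CCC1 | intermediate
7 | methyl 4,4-dimethoxybutanoate | COC(=O)CCC(OC)OC | starting material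
8 | 4,4-dimethoxybutanoic acid | OC(=O)CCC(OC)OC | intermediate
9 | (1S,2E)-2-ethylidene-6,6-dimethylcyclohexyl 4,4-dimethoxybutanoate | C/C=C1/[C@@H](OC(=O)CCC(OC)OC)C(C)(C)CCC1 | intermediate
10 | trimethylsilyl ketene acetal of 9 (not isolated; geometry of no consequence) | C/C=C1/[C@@H](O/C(=C\CC(OC)OC)O[Si](C)(C)C)C(C)(C)CCC1 | intermediate
11 | trimethylsilyl (3S)-2-(2,2-dimethoxyethyl)-3-(3,3-dimethylcyclohex-1-en-1-yl)butanoate (not isolated) | C[Si](C)(C)OC(=O)C(CC(OC)OC)[C@H](C)C1=CC(C)(C)CCC1 | intermediate
12 | (3S)-2-(2,2-dimethoxyethyl)-3-(3,3-dimethylcyclohex-1-en-1-yl)butanoic acid | OC(=O)C(CC(OC)OC)[C@H](C)C1=CC(C)(C)CCC1 | intermediate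
13 | dilithium enediolate of 12 (not isolated) | [Li+].[Li+].[O-]C([O-])=C(CC(OC)OC)[C@H](C)C1=CC(C)(C)CCC1 | intermediate
14 | (2R,3R)-2-(2,2-dimethoxyethyl)-3-(3,3-dimethylcyclohex-1-en-1-yl)-2-methylbutanoic acid | OC(=O)[C@](C)(CC(OC)OC)[C@H](C)C1=CC(C)(C)CCC1 | intermediate
15 | (2R,3R)-2-(2,2-dimethoxyethyl)-3-(3,3-dimethylcyclohex-1-en-1-yl)-2-methylbutan-1-ol | OC[C@](C)(CC(OC)OC)[C@H](C)C1=CC(C)(C)CCC1 | intermediate
16 | tert-butyldiphenylsilyl ether of 15 | CC(C)(C)[Si](OC[C@](C)(CC(OC)OC)[C@H](C)C1=CC(C)(C)CCC1)(c1ccccc1)c1ccccc1 | intermediate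
17 | (3R,4R)-3-{[tert-butyl(diphenyl)silyl]oxymethyl}-4-(3,3-dimethylcyclohex-1-en-1-yl)-3-methylpentanal | CC(C)(C)[Si](OC[C@](C)(CC=O)[C@H](C)C1=CC(C)(C)CCC1)(c1ccccc1)c1ccccc1 | intermediate
18 | (1R,3R,4R,8aS)-3-{[tert-butyl(diphenyl)silyl]oxymethyl}-3,4,8,8-tetramethyl-1,2,3,4,6,7,8,8a-octahydronaphthalen-1-ol | CC(C)(C)[Si](OC[C@]1(C)C[C@@H](O)[C@@H]2C(=CCCC2(C)C)[C@H]1C)(c1ccccc1)c1ccccc1 | intermediate
19 | S-methyl xanthate of 18 | CC(C)(C)[Si](OC[C@]1(C)C[C@@H](OC(=S)SC)[C@@H]2C(=CCCC2(C)C)[C@H]1C)(c1ccccc1)c1ccccc1 | intermediate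
20 | tert-butyl(diphenyl){[(1R,2R,4aS)-1,2,5,5-tetramethyl-1,2,3,4,4a,5,6,7-octahydronaphthalen-2-yl]methoxy}silane | CC(C)(C)[Si](OC[C@]1(C)CC[C@@H]2C(=CCCC2(C)C)[C@H]1C)(c1ccccc1)c1ccccc1 | intermediate
21 | [(1R,2R,4aS)-1,2,5,5-tetramethyl-1,2,3,4,4a,5,6,7-octahydronaphthalen-2-yl]methanol | OC[C@]1(C)CC[C@@H]2C(=CCCC2(C)C)[C@H]1C | intermediate
22 | (1R,2R,4aS)-1,2,5,5-tetramethyl-1,2,3,4,4a,5,6,7-octahydronaphthalene-2-carbaldehyde | O=C[C@]1(C)CC[C@@H]2C(=CCCC2(C)C)[C@H]1C | intermediate
23 | (1S,2R,4aS)-2-(2-methoxyethenyl)-1,2,5,5-tetramethyl-1,2,3,4,4a,5,6,7-octahydronaphthalene (E/Z mixture) | COC=C[C@]1(C)CC[C@@H]2C(=CCCC2(C)C)[C@H]1C | intermediate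
24 | (R)-but-3-ene-1,2-diol | C=C[C@@H](O)CO | starting material
25 | tert-butyl acrylate | C=CC(=O)OC(C)(C)C | starting material
26 | tert-butyl (2E,4R)-4,5-dihydroxypent-2-enoate | OC[C@H](O)/C=C/C(=O)OC(C)(C)C | intermediate
27 | (2R,3E)-5-tert-butoxy-2-hydroxy-5-oxopent-3-enoic acid | OC(=O)[C@H](O)/C=C/C(=O)OC(C)(C)C | intermediate
28 | 5-tert-butyl 1-methyl (2R,3E)-2-hydroxypent-3-enedioate | COC(=O)[C@H](O)/C=C/C(=O)OC(C)(C)C | intermediate
29 | mixed iodoacetal from 23 and 28 (mixture at C1 and C8) | COC(O[C@H](/C=C/C(=O)OC(C)(C)C)C(=O)OC)C(I)[C@]1(C)CC[C@@H]2C(=CCCC2(C)C)[C@H]1C | intermediate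
30 | methyl (2R,3R)-3-(2-tert-butoxy-2-oxoethyl)-5-methoxy-4-(decalinyl)oxolane-2-carboxylate (mixture at C1 and C8) | COC1O[C@@H](C(=O)OC)[C@H](CC(=O)OC(C)(C)C)C1[C@]2(C)CC[C@@H]3C(=CCCC3(C)C)[C@H]2C | intermediate
31 | methyl (2R,3R)-3-(2-tert-butoxy-2-oxoethyl)-4-(decalinyl)-2,3-dihydrofuran-2-carboxylate | COC(=O)[C@@H]1OC=C([C@]2(C)CC[C@@H]3C(=CCCC3(C)C)[C@H]2C)[C@H]1CC(=O)OC(C)(C)C | intermediate
32 | C1 oxocarbenium ion from C8 protonation of 31 (not isolated) | COC(=O)[C@@H]1[O+]=C[C@@H]([C@]2(C)CC[C@@H]3C(=CCCC3(C)C)[C@H]2C)[C@H]1CC(=O)OC(C)(C)C | intermediate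
33 | methyl (1S,5R,6R,8R)-3-oxo-8-[(1S,2R,4aS)-1,2,5,5-tetramethyl-1,2,3,4,4a,5,6,7-octahydronaphthalen-2-yl]-2,7-dioxabicyclo[3.2.1]octane-6-carboxylate | COC(=O)[C@@H]1O[C@H]2OC(=O)C[C@@H]1[C@@H]2[C@]1(C)CC[C@@H]2C(=CCCC2(C)C)[C@H]1C | target

Total step count: 23. Longest linear sequence: 19 (steps 1–3, 5–16, 20–23).

Steps most likely to fail

Step 11. The two chair-like closures may differ too little. The equatorial C1′ methyl group of the wanted chair pays for a close contact with C8′H2, so attack on the other alkene face could compete. Chloride capture of the C8a′ cation could also divert material.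

The fallback sets out from 18 obtained as a mixture of C4a′ epimers and resets C4a′ through the C4′ oxygen:
- Dess–Martin oxidation gives the β,γ-unsaturated C4′ ketone as an epimer mixture F1.
- KN(SiMe3)2 at −78 °C removes the doubly activated C4a′–H to give the potassium dienolate F2.
- Kinetic α-protonation with acetic acid at −78 °C, expected from the face away from the C1′ and C2′ methyl groups, gives the ketone with the natural C4a′ configuration F3.
- LiBH(sBu)3 then attacks the carbonyl group equatorially, because the axial C2′ methyl group blocks the axial path. This returns the axial alcohol, and the route is rejoined at 18.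

Step 23. Protonation of C8 may occur from the face of the ester arm, giving the C8 epimer, or the acid may shift the C8′=C8a′ alkene.

The fallback sets out from 31 and replaces the proton by iodine:
- N-iodosuccinimide in CH2Cl2 at −40 °C brings about an iodolactonisation, which is strictly anti. Iodine adds to C8 opposite the ester arm and the tert-butyl ester closes on C1 with loss of isobutene, giving the C8 tertiary iodide of the bicyclic lactone F4.
- Bu3SnH with Et3B and air then removes iodine through the bridge radical. This radical should take hydrogen from the side of the O7–C6 bridge so that the decalin stays over the lactone, and the route is rejoined at 33.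

Step 22. Removal of the hindered C8–H may be slow. That would allow premature capture of the oxocarbenium ion by the tert-butyl ester, or cleavage of the ring C1–O7 bond.

The fallback sets out from 30 and uses a neutral syn-elimination:
- PhSeH with BF3·OEt2 at −78 °C exchanges methoxy for the anomeric phenyl selenide F5. The selenide should settle trans to the decalin and hence cis to C8–H.
- One equivalent of mCPBA at −78 °C gives the selenoxide F6.
- F6 eliminates on warming in the presence of iPr2NH, and the route is rejoined at 31.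

Further compounds
F1 | step 11 | C4′ ketone from 18 as C4a′ epimer mixture | CC(C)(C)[Si](OC[C@]1(C)CC(=O)C2C(=CCCC2(C)C)[C@H]1C)(c1ccccc1)c1ccccc1
F2 | step 11 | potassium C4′–C4a′–C8a′–C8′ dienolate | CC(C)(C)[Si](OC[C@]1(C)CC([O-])=C2C(=CCCC2(C)C)[C@H]1C)(c1ccccc1)c1ccccc1.[K+]
F3 | step 11 | C4′ ketone with natural C4a′ configuration | CC(C)(C)[Si](OC[C@]1(C)CC(=O)[C@@H]2C(=CCCC2(C)C)[C@H]1C)(c1ccccc1)c1ccccc1
F4 | step 23 | 8-iodo derivative of 33 | COC(=O)[C@@H]1O[C@H]2OC(=O)C[C@@H]1[C@]2(I)[C@]1(C)CC[C@@H]2C(=CCCC2(C)C)[C@H]1C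
F5 | step 22 | C1 phenyl selenide from 30 | COC(=O)[C@@H]1OC([Se]c2ccccc2)C([C@]3(C)CC[C@@H]4C(=CCCC4(C)C)[C@H]3C)[C@H]1CC(=O)OC(C)(C)C
F6 | step 22 | C1 phenyl selenoxide | COC(=O)[C@@H]1OC([Se](=O)c2ccccc2)C([C@]3(C)CC[C@@H]4C(=CCCC4(C)C)[C@H]3C)[C@H]1CC(=O)OC(C)(C)C
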